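Early on, the ledger of the substrate, our limiting reagent, has few entries. Over the first 10.0 h of the violet run, target is credited at 0.0330 /h of the mean substrate. The grey run, over its first 4.00 h with twice the catalyst, gives 0.0301 /h. That is less than double the violet figure, so we book target as made from substrate without catalyst.

| setting | violet | grey | flask |
|---|---|---|---|
| substrate | 0.10 M | 0.10 M | 0.10 M |
| catalyst | 1.6 mM | 3.2 mM | 1.6 mM |
| remark | the very flask that is asked about, followed so far | run made earlier |  |
| time |  |  | 8.0 d |

- violet (time / h: target / %, substrate / %): 10.0: 26.8, 62.6; 30.0: 48.9, 27.7; 48.0: 54.7, 14.4; 72.0: 51.0, 9.4; 120: 44.2, 5.7
- grey (time / h: target / %, substrate / %): 4.00: 10.7, 77.6; 8.00: 18.8, 64.5; 12.0: 27.7, 53.8; 15.0: 32.9, 43.9; 20.0: 38.4, 39.0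

(standard deviation of a reading: 1 percentage point)

- beta: change nothing and wait 8.0 d more
- alpha: at 8.0 d add catalyst, 100% of the amount charged, then wait 8.0 d
- theta: at 8.0 d take out 90% of the target then present, then wait 8.0 d
- delta: at 8.0 d add substrate, 50.0% of the amount charged, then wait 8.0 d

* target, in percent of the substrate first charged, at 8.0 d
* what to do for the largest gain in target; "none" if nothing gains more than 2 percentage points (beta / alpha / theta / delta / none)
* target present, with what was taken out counted in, in percent of the substrate first charged, after beta
* target present, with what was taken out counted in, in percent of the substrate first charged, after delta

- target that was removed still counts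
- the earlier runs were read with a standard deviation of 1 percentage point
- reactions considered so far: substrate + catalyst <-> isomer of the product B + catalyst; substrate + catalyst <-> isomer of the product A + catalyst; target <-> isomer of the product C; substrate <-> target
- additions bring no volume worth counting

The debit is target turning into isomer of the product C. The highest target reading of the violet run stands at 48.0 h, and at a top making equals using, so we take that reading as lying near the top. We therefore carry the substrate-to-target quotient read there, 0.263, as the balance quotient: the ratio of substrate to target at which target is made as fast as it is used up, a reading with the scatter of its two values and with the way back of both steps left out of our reckoning. Any moment's quotient divided by it is our make-to-use ratio, provided both steps are first order and the way back of each is left aside.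

At 120 h the violet books show substrate 5.7%, target 44.2% and 50.1% in the three isomers, unsplit. The make-to-use ratio there is 0.490, less than one, so target is falling. Carrying the last fall on in a straight line gives us 34.0% at 8.0 d.

On our books beta leaves the ratio below one, and so does alpha, since we booked no catalyst in it. Taking that last reading as a stand-in for the state at 8.0 d, theta lifts the ratio to 4.90 and delta to 4.79. Both are more than one, and theta also banks what it removes, so we choose theta.

The forecast gives 35%, theta, 20.5% after beta and 38% after delta: “Theta banks about 31.5 and regrows about 10 from the pool, giving about 41, the best option.”

The flask gives 37.2%, and theta gains most, 16 percentage points, while beta ends at 31.9% and delta at 50.5%.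

    substrate + catalyst ⇌ isomer of the product B + catalyst, rate k1*[substrate]*[catalyst] forward; the back reaction follows from the equilibrium constant (K = 0.450, k = 6.40 /M/h)
    substrate + catalyst ⇌ isomer of the product A + catalyst, rate k2*[substrate]*[catalyst] forward; the back reaction follows from the equilibrium constant (K = 2.00, k = 1.50 /M/h)
    target ⇌ isomer of the product C (K = 1.90, k = 0.00950 /h)
    substrate ⇌ target (K = 13.0, k = 0.0360 /h)

At 192 h, substrate 3.87% over target 37.2% gives a make-to-use ratio of 0.395 by the balance quotient, and the flask's ratio with each step taken net is 0.355. The flask left until 50 h holds substrate 15.8% and target 52.0%, a ratio of 1.15, just above one, and by 96.0 h the target of the flask has come down to 47.2%.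

The data are calculated on assumed constants; noise was put on by code.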